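**Plan**
- Retrosynthetic cuts, in order: the methyl ester (back to a lactone on 7-O), C8–CH of the side chain, C6–CH2 of the prenyl group, O1–C2 of ring B, and C4–C4a of the acyl group.
- Forward order: ring A is bought as phloroglucinol. It is tigloylated, the para oxygen is silylated, ring B is closed, and the prenyl group is moved from 5-O to C6. A temporary lactone ring C is then built across 7-O/C8 and opened with methanol.
- Enabling feature: ring B is a β-aryloxy ketone (O1–C2–C3–C4=O), so O1–C2 is a retro-oxa-Michael bond. C4 hangs on C4a between the oxygen-bearing C5 and C8a, and in the open E-enone these two ortho hydroxyls are mirror images, so only one ring B can form.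
- Stereochemistry: C2 (R) and the kinetic cis C3 (S) come from quinine in the ring closure. The side-chain centre (R) comes from a chiral triazolium carbene catalyst.
- C3 is alpha to C4=O and belongs to the less stable cis isomer, so every step after the closure avoids free base and strong acid.

Key step: step 4

Assumption: the facial control of the aminoindanol-derived triazolium salt in step 10 is carried over from its annulations of ynals with naphthols and kojic-acid-type enols. Both antipodes are commercial, and the route is written for the one that delivers the R centre.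

Step 1
Reactants: 1 tiglic acid, (E)-2-methylbut-2-enoic acid
Product: 2 (E)-2-methylbut-2-enoyl chloride (tigloyl chloride)
Conditions: (COCl)2 (1.2 equiv), DMF (cat.), CH2Cl2, 0 °C to rt; distillation
Reagents that add atoms: oxalyl chloride, ClC(=O)C(=O)Cl
Why: DMF-catalysed acyl chloride formation with oxalyl chloride runs near room temperature and gives only gaseous by-products, so the E geometry of the trisubstituted alkene should pass unchanged into 2.

Step 2
Reactants: 3 phloroglucinol; 2 (E)-2-methylbut-2-enoyl chloride
Product: 4 (E)-2-methyl-1-(2,4,6-trihydroxyphenyl)but-2-en-1-one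
Conditions: AlCl3 (3.5 equiv), CH2Cl2–MeNO2, 0 °C to rt; poured on ice/1 M HCl
Reagents that add atoms: none
Why: Friedel–Crafts C-acylation of the threefold activated ring has only one kind of ring carbon to attack and stops after one acylation because the ketone deactivates the ring, while the aluminium chelate between the ortho phenoxides and the carbonyl, the low temperature and the cold acidic quench should keep the enone from closing.

Step 3
Reactants: 4 (E)-2-methyl-1-(2,4,6-trihydroxyphenyl)but-2-en-1-one
Product: 5 (E)-1-[2,6-dihydroxy-4-(triisopropylsilyloxy)phenyl]-2-methylbut-2-en-1-one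
Conditions: TIPSCl (1.05 equiv), imidazole (2 equiv), CH2Cl2–DMF, 0 °C
Reagents that add atoms: chlorotriisopropylsilane, CC(C)[Si](Cl)(C(C)C)C(C)C
Why: Selective silyl ether formation relies on the two ortho hydroxyls being hydrogen-bonded to and shielded by the ketone, so that the bulky chlorosilane takes the free and more acidic para hydroxyl, which keeps the mirror plane of the ring, removes the proton that would otherwise tie up the amine catalyst and makes the substrate soluble in chlorobenzene, any ring-closed racemic material formed here being removed by chromatography.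

Step 4
Reactants: 5 (E)-1-[2,6-dihydroxy-4-(triisopropylsilyloxy)phenyl]-2-methylbut-2-en-1-one
Product: 7 (2R,3S)-5-hydroxy-2,3-dimethyl-7-(triisopropylsilyloxy)chroman-4-one, via ring-B enol 6 (not isolated)
Conditions: (−)-quinine (10 mol %), PhCl, 10 °C; cold aq citric acid wash as soon as 5 is consumed
Reagents that add atoms: none
Why: The quinuclidine nitrogen of quinine takes the proton of one ortho hydroxyl of 5 while the alkaloid hydroxyl hydrogen-bonds to the enone carbonyl, and the ion-paired phenoxide adds to the β-carbon to form O1–C2 and the ring-B enol 6, which is then protonated at C3. The closest known reaction is the cinchona-alkaloid-catalysed intramolecular oxa-Michael addition of ortho-tigloylphenols to 2,3-dimethylchroman-4-ones, shown on phloroglucinol ethers and on hydroxycoumarins. Ring B closes in the 6-endo-trig mode, both alkene carbons ending up inside the new ring. C2 (R) is controlled by the chiral ion pair, which presents one face of the fixed E-alkene to the phenoxide, and C3 (S) is controlled by kinetic proton return from the quinuclidinium to the enol face opposite the pseudoaxial C2 methyl, which leaves the two methyls cis. The step needs site selectivity between two phenols, which the mirror symmetry of 5 makes moot, a catalysed rate well above the background closure, which the non-polar solvent, the low temperature and the silylated para oxygen should secure, and kinetic control at C3. For the last point the amine is washed out at once, before it can equilibrate 7 to the trans isomer.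

Step 5
Reactants: 8 2-methylbut-3-en-2-ol
Product: 10 tert-butyl 2-methylbut-3-en-2-yl carbonate, via lithium alkoxide 9 (not isolated)
Conditions: n-BuLi (1.0 equiv), THF, −78 to 0 °C; Boc2O, 0 °C to rt; H2O quench
Reagents that add atoms: di-tert-butyl dicarbonate, CC(C)(C)OC(=O)OC(=O)OC(C)(C)C; n-butyllithium, [Li]CCCC (lithium of 9 only)
Why: Acylation of a tertiary lithium alkoxide with Boc2O, in which tert-butyl carbonate is the leaving group, is the standard entry to mixed tertiary allylic carbonates that a chloroformate and an amine base reach only sluggishly.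

Step 6
Reactants: 7 (2R,3S)-5-hydroxy-2,3-dimethyl-7-(triisopropylsilyloxy)chroman-4-one; 10 tert-butyl 2-methylbut-3-en-2-yl carbonate
Product: 11 (2R,3S)-2,3-dimethyl-5-(2-methylbut-3-en-2-yloxy)-7-(triisopropylsilyloxy)chroman-4-one
Conditions: Pd(PPh3)4 (5 mol %), 10 (1.5 equiv), THF, 0–5 °C
Reagents that add atoms: none
Why: Tsuji–Trost O-allylation: zerovalent palladium ionises 10 with loss of CO2, the tert-butoxide set free deprotonates the only free phenol, and at low temperature the phenoxide attacks the more substituted end of the 1,1-dimethylallyl palladium cation to give the branched ether without any added base, so that C3 is left alone.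

Step 7
Reactants: 11 (2R,3S)-2,3-dimethyl-5-(2-methylbut-3-en-2-yloxy)-7-(triisopropylsilyloxy)chroman-4-one
Product: 13 (2R,3S)-5-hydroxy-2,3-dimethyl-6-(3-methylbut-2-enyl)-7-(triisopropylsilyloxy)chroman-4-one, via C6 dienone 12 (not isolated)
Conditions: PhMe (degassed), 110 °C, sealed tube
Reagents that add atoms: none
Why: Aromatic Claisen rearrangement: the [3,3] shift from 5-O can end only at C6 because the other ortho carbon C4a is fully substituted, it turns the branched allyl unit into the linear prenyl group, the gem-dimethyl group lowers the barrier enough for neutral toluene, and tautomerisation of dienone 12 restores the chelated 5-hydroxyl faster than any further shift towards C8.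

Step 8
Reactants: 13 (2R,3S)-5-hydroxy-2,3-dimethyl-6-(3-methylbut-2-enyl)-7-(triisopropylsilyloxy)chroman-4-one
Product: 14 (2R,3S)-5,7-dihydroxy-2,3-dimethyl-6-(3-methylbut-2-enyl)chroman-4-one
Conditions: TBAF/AcOH (1:1, 1.2 equiv), THF, 0 °C
Reagents that add atoms: none
Why: Fluoride-induced cleavage of the aryl silyl ether is fast at 0 °C because the C7 phenoxide is a vinylogous carboxylate leaving group, and the acetic acid buffer protonates it at once so that no base able to enolise the C4 ketone is present.

Step 9
Reactants: 15 hex-2-yn-1-ol
Product: 16 hex-2-ynal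
Conditions: MnO2 (activated, excess), CH2Cl2, rt
Reagents that add atoms: none
Why: Oxidation with activated MnO2 is selective for propargylic alcohols and stops at the ynal without over-oxidation or migration of the triple bond.

Step 10
Reactants: 14 (2R,3S)-5,7-dihydroxy-2,3-dimethyl-6-(3-methylbut-2-enyl)chroman-4-one; 16 hex-2-ynal
Product: 17 (2R,3S,10R)-5-hydroxy-2,3-dimethyl-6-(3-methylbut-2-enyl)-10-propyl-2,3,9,10-tetrahydro-4H,8H-pyrano[2,3-f]chromene-4,8-dione
Conditions: cis-2-mesityl-5a,10b-dihydro-4H,6H-indeno[2,1-b][1,2,4]triazolo[4,3-d][1,4]oxazin-2-ium chloride (10 mol %, the enantiomer that gives 10R), 16 (1.3 equiv), PhMe, 40 °C, no added base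
Reagents that add atoms: none
Why: Carbene-catalysed redox annulation of an ynal with a stable enol (Coates–Claisen type): the carbene turns 16 by internal redox into a catalyst-bound α,β-unsaturated acyl azolium, the 7-hydroxyl, whose acidity matches that of the enols and naphthols known in this reaction, adds to its carbonyl and a [3,3] shift joins the β-carbon to C8, the only unsubstituted ring carbon, after which acylation of 7-O closes ring C and frees the catalyst, the aminoindanol backbone shielding one face of the acyl azolium so that C10 is set as R under catalyst control.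

Step 11
Reactants: 17 (2R,3S,10R)-5-hydroxy-2,3-dimethyl-6-(3-methylbut-2-enyl)-10-propyl-2,3,9,10-tetrahydro-4H,8H-pyrano[2,3-f]chromene-4,8-dione
Product: 18 methyl (3R)-3-[(2R,3S)-5,7-dihydroxy-2,3-dimethyl-6-(3-methylbut-2-enyl)-4-oxochroman-8-yl]hexanoate
Conditions: MeOH (solvent), camphorsulfonic acid (5 mol %), rt; solid NaHCO3 before concentration below 25 °C
Reagents that add atoms: methanol, CO
Why: Acid-catalysed transesterification opens ring C because the lactone is the aryl ester of a vinylogous acid and thus an activated acyl donor, the large excess of methanol drives the equilibrium to the hydroxy ester, the mild acid touches neither the prenyl alkene nor any of the three stereocentres, and neutralisation before concentration prevents the ring from closing again.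

**Compound list**
1 | tiglic acid, (E)-2-methylbut-2-enoic acid | C/C=C(\C)C(=O)O | starting material
2 | (E)-2-methylbut-2-enoyl chloride | C/C=C(\C)C(=O)Cl | intermediate
3 | phloroglucinol | Oc1cc(O)cc(O)c1 | starting material
4 | (E)-2-methyl-1-(2,4,6-trihydroxyphenyl)but-2-en-1-one | C/C=C(\C)C(=O)c1c(O)cc(O)cc1O | intermediate
5 | (E)-1-[2,6-dihydroxy-4-(triisopropylsilyloxy)phenyl]-2-methylbut-2-en-1-one | C/C=C(\C)C(=O)c1c(O)cc(O[Si](C(C)C)(C(C)C)C(C)C)cc1O | intermediate
6 | (2R)-2,3-dimethyl-7-(triisopropylsilyloxy)-2H-chromene-4,5-diol (ring-B enol, not isolated) | CC(C)[Si](Oc1cc(O)c2c(c1)O[C@H](C)C(C)=C2O)(C(C)C)C(C)C | intermediate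
7 | (2R,3S)-5-hydroxy-2,3-dimethyl-7-(triisopropylsilyloxy)chroman-4-one (cis) | CC(C)[Si](Oc1cc(O)c2c(c1)O[C@H](C)[C@H](C)C2=O)(C(C)C)C(C)C | intermediate
8 | 2-methylbut-3-en-2-ol | CC(C)(O)C=C | starting material
9 | lithium 2-methylbut-3-en-2-olate (not isolated) | [Li+].[O-]C(C)(C)C=C | intermediate
10 | tert-butyl 2-methylbut-3-en-2-yl carbonate | C=CC(C)(C)OC(=O)OC(C)(C)C | intermediate
11 | (2R,3S)-2,3-dimethyl-5-(2-methylbut-3-en-2-yloxy)-7-(triisopropylsilyloxy)chroman-4-one | CC(C)[Si](Oc1cc(OC(C)(C)C=C)c2c(c1)O[C@H](C)[C@H](C)C2=O)(C(C)C)C(C)C | intermediate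
12 | (2R,3S)-2,3-dimethyl-6-(3-methylbut-2-enyl)-7-(triisopropylsilyloxy)-2,3-dihydrochromene-4,5(6H)-dione (C6 epimers, not isolated) | CC(C)=CCC1C(=O)C2=C(C=C1O[Si](C(C)C)(C(C)C)C(C)C)O[C@H](C)[C@H](C)C2=O | intermediate
13 | (2R,3S)-5-hydroxy-2,3-dimethyl-6-(3-methylbut-2-enyl)-7-(triisopropylsilyloxy)chroman-4-one | CC(C)=CCc1c(O)c2c(cc1O[Si](C(C)C)(C(C)C)C(C)C)O[C@H](C)[C@H](C)C2=O | intermediate
14 | (2R,3S)-5,7-dihydroxy-2,3-dimethyl-6-(3-methylbut-2-enyl)chroman-4-one | CC(C)=CCc1c(O)c2c(cc1O)O[C@H](C)[C@H](C)C2=O | intermediate
15 | hex-2-yn-1-ol | CCCC#CCO | starting material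
16 | hex-2-ynal | CCCC#CC=O | intermediate
17 | (2R,3S,10R)-5-hydroxy-2,3-dimethyl-6-(3-methylbut-2-enyl)-10-propyl-2,3,9,10-tetrahydro-4H,8H-pyrano[2,3-f]chromene-4,8-dione | CCC[C@@H]1CC(=O)Oc2c(CC=C(C)C)c(O)c3c(c21)O[C@H](C)[C@H](C)C3=O | intermediate
18 | methyl (3R)-3-[(2R,3S)-5,7-dihydroxy-2,3-dimethyl-6-(3-methylbut-2-enyl)-4-oxochroman-8-yl]hexanoate | CCC[C@H](CC(=O)OC)c1c(O)c(CC=C(C)C)c(O)c2c1O[C@H](C)[C@H](C)C2=O | target

Total step count: 11. Longest linear sequence: 9 (steps 1, 2, 3, 4, 6, 7, 8, 10, 11).

**Steps most likely to fail**

**Step 10.**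
- Risk: the acyl azolium may be drained by plain O-acylation of the 7-hydroxyl instead of bond formation at C8. Facial selectivity may also be poor with a linear alkyl ynal on a phenol that is flanked on both sides.
- Fallback: it sets out from 14 and comes back at 17, and it changes the electrophile from an acyl azolium to an iminium ion.
- 14 and commercial (E)-hex-2-enal are combined in toluene at 0 °C with benzoic acid and the antipode of diphenylprolinol trimethylsilyl ether that gives the 10R centre.
- Friedel–Crafts-type conjugate addition of C8, followed by closure of the 7-hydroxyl on the freed aldehyde, should give the tricyclic lactol F1.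
- Dess–Martin periodinane in CH2Cl2 then oxidises the lactol carbon to give 17. The remaining 5-hydroxyl is chelated and has no open ortho or para position.

**Step 6.**
- Risk: the hydrogen-bonded 5-hydroxyl may be too poor a nucleophile for the allyl palladium cation. Re-ionisation of the branched ether may also let it drift to the linear ether, which on heating would send the prenyl group towards C8.
- Fallback: it sets out from 7 and comes back at 13. It builds the prenyl group in two stages and replaces steps 5 to 7.
- Mitsunobu etherification of the 5-hydroxyl with allyl alcohol (PPh3, DIAD, THF, 0 °C to rt) is neutral and known for chelated 5-hydroxyls of flavanones. It should give the 5-O-allyl ether F2.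
- A Claisen rearrangement assisted by Eu(fod)3 in toluene moves the allyl group to C6 and gives the 6-allyl phenol F3.
- Cross metathesis with excess 2-methylbut-2-ene (second-generation Grubbs catalyst, CH2Cl2, 40 °C) converts the allyl into the prenyl group of 13.

**Step 4.**
- Risk: uncatalysed closure through the second ortho hydroxyl may erode the enantiomeric purity, and amine-induced enolisation may leak the cis isomer to the trans isomer before conversion is complete.
- Fallback: it sets out from 3 and comes back at 7, replacing steps 1 to 4. It takes both centres from the chiral pool and forms O1–C2 by SN2 displacement instead of conjugate addition.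
- 3 is converted with MOMCl and i-Pr2NEt into 1,3,5-tris(methoxymethoxy)benzene F4, which n-BuLi in THF at 0 °C lithiates between two ether groups to the aryllithium F5.
- In parallel, commercial methyl (S)-3-hydroxybutanoate undergoes Fráter–Seebach alkylation (LiN(i-Pr)2, 2 equiv, MeI, THF, −78 to 0 °C) to the anti hydroxy ester F6.
- MeNH(OMe)·HCl and i-PrMgCl turn F6 into the Weinreb amide F7.
- An excess of F5 adds to F7 at −78 °C to give the protected hydroxy ketone F8. Dilute HCl in MeOH then removes the three acetals to give the tetrol ketone F9.
- Mitsunobu cyclisation (PPh3, DIAD, THF, 0 °C) lets an ortho phenol displace the activated carbinol with inversion. The anti (S,S) array thus becomes the cis dihydroxychromanone F10.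
- Silylation of the free 7-hydroxyl (TIPSCl, imidazole, 0 °C) gives 7.

**Further compounds**
F1 | step 10 | (2R,3S,10R)-5,8-dihydroxy-2,3-dimethyl-6-(3-methylbut-2-enyl)-10-propyl-2,3,9,10-tetrahydro-4H,8H-pyrano[2,3-f]chromen-4-one (both C8 epimers) | CCC[C@@H]1CC(O)Oc2c(CC=C(C)C)c(O)c3c(c21)O[C@H](C)[C@H](C)C3=O
F2 | step 6 | (2R,3S)-5-allyloxy-2,3-dimethyl-7-(triisopropylsilyloxy)chroman-4-one | CC(C)[Si](Oc1cc(OCC=C)c2c(c1)O[C@H](C)[C@H](C)C2=O)(C(C)C)C(C)C
F3 | step 6 | (2R,3S)-6-allyl-5-hydroxy-2,3-dimethyl-7-(triisopropylsilyloxy)chroman-4-one | C=CCc1c(O)c2c(cc1O[Si](C(C)C)(C(C)C)C(C)C)O[C@H](C)[C@H](C)C2=O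
F4 | step 4 | 1,3,5-tris(methoxymethoxy)benzene | COCOc1cc(OCOC)cc(OCOC)c1
F5 | step 4 | 2,4,6-tris(methoxymethoxy)phenyllithium | [Li]c1c(OCOC)cc(OCOC)cc1OCOC
F6 | step 4 | methyl (2S,3S)-3-hydroxy-2-methylbutanoate | COC(=O)[C@@H](C)[C@H](C)O
F7 | step 4 | (2S,3S)-3-hydroxy-N-methoxy-N,2-dimethylbutanamide | CON(C)C(=O)[C@@H](C)[C@H](C)O
F8 | step 4 | (2S,3S)-3-hydroxy-2-methyl-1-[2,4,6-tris(methoxymethoxy)phenyl]butan-1-one | COCOc1cc(OCOC)c(C(=O)[C@@H](C)[C@H](C)O)c(OCOC)c1
F9 | step 4 | (2S,3S)-3-hydroxy-2-methyl-1-(2,4,6-trihydroxyphenyl)butan-1-one | Oc1cc(O)c(C(=O)[C@@H](C)[C@H](C)O)c(O)c1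
F10 | step 4 | (2R,3S)-5,7-dihydroxy-2,3-dimethylchroman-4-one | Oc1cc(O)c2c(c1)O[C@H](C)[C@H](C)C2=O
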